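**Remark on the chemistry.** The target has no stereocentre. Intermediates 2, 6, 7 and 9 are racemic and their stereocentres are all erased later, so no configuration has to be controlled.

## Analysis of the target

The target is 5,7-dihydroxy-2-(4-hydroxy-2,5-dimethoxyphenyl)-6-methoxy-4H-chromen-4-one. It is a flavone with a benzo ring A (C4a, C5 to C8, C8a), a pyranone ring C (O1, C2, C3, C4) and an aryl ring B on C2. It is achiral, so the whole difficulty is regiochemical. Ring A carries oxygen at C5, C6, C7 and C8a and carbon at C4a, with hydrogen only at C8. Of the three contiguous oxygens at C5, C6 and C7, only the middle one is methylated, so the methyl group cannot be placed by selective alkylation of a preformed triol. The C4a carbon must also sit next to C5 and not next to C7. Ring B has a free hydroxyl at C4' between a hydrogen and a methoxy group, which again needs a differentiated oxygen. The free 5,7-dihydroxy system and the 4'-phenol are electron-rich and oxidise easily under base, and C8 is nucleophilic, so the phenols should be unveiled last. The strategy rests on C6 lying para to C8a. A 4-alkenyl-4-methoxycyclobutenone that opens and recloses thermally writes exactly this pattern: its C4 methoxy becomes C6–OMe, its carbonyl carbon becomes C8a–OH, and every other ring A oxygen arrives separately protected.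

## Retrosynthetic reasoning

**24 from 23.** Three O–alkyl bonds are cut: methyl on O5, isopropyl on O7 and benzyl on O4'. One boron Lewis acid can remove all three, each for its own reason (peri chelation to the C4 carbonyl, a secondary alkyl group, a benzylic group). The methyl ethers at C6, C2' and C5' have none of these handles. The forward step must stop before the C6 methyl ether is attacked.

**23 from 21.** Ring C is opened at O1–C2. In 21 the oxygen on C8a is the only one masked as an acetal. Acid frees it (22), it alone can add to the ring B carbonyl, and loss of water gives the pyranone. No aryl–oxygen bond has to be made.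

**21 from 11 and 19.** The C3–C4 bond is cut, which in the forward sense is acyl substitution at the ring A ester by the enolate of the ring B methyl ketone. The cut is placed here because the key step delivers C4 as an ester on C4a. The free phenol of 10 would become a phenoxide ortho to the ester and deactivate it, so it is first capped as the methoxymethyl ether 11. The same group is removed by the acid that closes ring C.

**10 from 7 (key disconnection).** Ring A is opened at C4a–C8a and refolded into a cyclobutenone by remaking the bond between the ketene carbon and the methoxy-bearing carbon. This turns a pentasubstituted benzene into a four-membered ring whose substituent order is fixed by two simple additions. The forward reaction must open the ring with the methoxy group turning outward (8), close the six-membered ring (9) and aromatise.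

**7 from 3 and 4.** The bond between the quaternary ring carbon and the β-carbon of the acrylate is cut, together with the O–methyl bond. Forward, 4 is lithiated at the β-carbon (5) and adds to the ketone-type carbonyl of 3; the other carbonyl is a vinylogous ester. The resulting alkoxide 6 lies cis to the ester and could lactonise, so it must be methylated cold in the same flask.

**3 from 1.** One C–O bond of the squarate is exchanged for C–H by hydride reduction (2) and acid-induced 1,3-transposition with loss of one isopropoxy group.

**19 from 12.** The acetyl C–C bond is cut back to aryl bromide 16 (through 17 and 18). The bromine goes para to the benzyloxy group of 15 by the normal directing pattern of a 1,2,4-trialkoxybenzene. Ether 15 comes from phenol 14, and 14 from aldehyde 12 by aryl migration to oxygen (formate 13). Direct Lewis-acid acetylation of 15 is avoided because it endangers the benzyl ether.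

## Alternatives that were turned down

**Alternative 1:** The C3–C4 and O–C2 bonds are made together, with the 1,3-dicarbonyl unit masked as an isoxazole. Aldoxime A1 is oxidised with PhI(OAc)2 in the presence of arylacetylene A2; the nitrile oxide A3 formed in the flask adds to the alkyne and gives the 3,5-diarylisoxazole A4.
- For: the cycloaddition is convergent and neutral, and its regiochemistry with terminal alkynes is dependable. The nitrile oxide, flanked by two ortho substituents, should resist dimerisation. It avoids acyl substitution at a hindered benzoate, and on that point it is stronger than the chosen route.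
- Against: the key step closes no ring of the target, and A1 already contains the whole ring A problem, a pentasubstituted benzaldehyde with a lone methoxy group between two protected oxygens. After the cycloaddition, N–O cleavage, hydrolysis, cyclodehydration and deprotection are still needed, and reductive N–O cleavage competes with the benzyl ethers.
- Comparison: the chosen strategy spends its key step on ring A and accepts a harder condensation afterwards.

**Alternative 2:** Ring A is closed at C4a–C5 from a pyranone that already carries ring B. Pyranone keto ester A5 is treated with LiN(SiMe3)2; C4a attacks the ester carbonyl and tautomerisation gives the 4'-O-benzyl flavone A6.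
- For: it is the shortest on paper. Ring A emerges with free hydroxyls at C5 and C7 and the methoxy group at C6, so no Lewis-acid dealkylation is needed. Its endgame is gentler than the chosen one.
- Against: the most acidic protons of A5 are at C6 and C8. C4a can only react through the extended enolate from C8, in competition with O-acylation, retro-Claisen cleavage of the α-methoxy-β-keto ester and base-induced opening of the pyranone. Assembling A5 has its own C- versus O-acylation problem.
- Comparison: the chosen key step is a unimolecular pericyclic reaction without base, whose regiochemistry is fixed by connectivity, at the price of protecting-group steps.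

**Alternative 3:** Ring C is closed at O1–C8a. Bromo diketone A7 undergoes intramolecular O-arylation of its enol under CuI, a diamine ligand and base to give flavone A8.
- For: copper-catalysed enol O-arylation forming a six-membered ring is reliable and needs no free phenol at C8a. The methoxymethyl groups on O5 and O7 come off with mild acid without risk to the C6 methyl ether, which is a gentler deprotection than BCl3.
- Against: A7 needs a ring A with bromine at C8a, ortho to the acyl group. Electrophilic bromination of the corresponding benzoyl compound would go to C8, which is activated by two oxygens, so the halogen and the oxygen pattern must be built stepwise by other means.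
- Comparison: its key step solves an easy bond. The chosen route makes ring C by plain cyclodehydration and uses its key step for the difficult ring.

Key step: step 3

## Route

Step 1
Reactants: 1 diisopropyl squarate
Product: 3 semisquarate 3-isopropoxycyclobut-3-ene-1,2-dione, via hydroxycyclobutenone 2 (not isolated)
Conditions: LiAlH(OtBu)3 (1.1 equiv), THF, −78 → −20 °C; then 6 M HCl, CH2Cl2, 0 °C → rt, same flask
Reagents that add atoms: water, O (supplies the oxygen of the new carbonyl group)
Why: The bulky hydride adds once, 1,2, to a squarate carbonyl; acid ionises the hydroxyl of 2 to an alkoxy-stabilised cyclobutenyl cation, water adds at the far end and propan-2-ol is lost, a known reduction and 1,3-carbonyl transposition of squarate esters.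

Step 2
Reactants: 3 semisquarate 3-isopropoxycyclobut-3-ene-1,2-dione; 4 methyl (E)-3-methoxyprop-2-enoate
Product: 7 methyl (E)-3-methoxy-3-(1-methoxy-2-isopropoxy-4-oxocyclobut-2-en-1-yl)prop-2-enoate (racemic), via vinyllithium 5 (not isolated), via lithium alkoxide 6 (not isolated)
Conditions: 4, LiN(iPr)2, THF, −90 °C; 3, −90 °C; MeOTf (3 equiv), −90 → −40 °C
Reagents that add atoms: methyl trifluoromethanesulfonate (MeOTf), COS(=O)(=O)C(F)(F)F
Why: The ester carbonyl directs deprotonation to the β-hydrogen cis to it, giving a chelated vinyllithium with retained geometry; this adds 1,2 to the ketone-type carbonyl of 3 (the one next to the isopropoxy-bearing carbon), and the alkoxide is O-methylated cold before it can attack the cis ester; the new stereocentre is racemic and is lost in step 3.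

Step 3
Reactants: 7 methyl (E)-3-methoxy-3-(1-methoxy-2-isopropoxy-4-oxocyclobut-2-en-1-yl)prop-2-enoate
Product: 10 methyl 6-hydroxy-2,3-dimethoxy-4-isopropoxybenzoate, via dienylketene 8 (not isolated), via cyclohexadienone 9 (not isolated)
Conditions: PhMe (0.02 M, degassed), 110 °C
Reagents that add atoms: none
Why: Heating opens the cyclobutenone by a conrotatory four-electron electrocyclic reaction that breaks the C1–C4 bond; the donor methoxy group on C4 rotates outward, so the alkenyl group turns inward and dienylketene 8 has its acrylate arm cis to the ketene. The ketene carbon (future C8a) and the ester-bearing alkene carbon (future C4a) then join in a thermally allowed disrotatory six-electron electrocyclisation, which closes ring A as cyclohexadienone 9. The sp3 centre created at C4a in 9 is not controlled and need not be, because enolisation removes it at once and gives the aromatic, hydrogen-bonded salicylate 10. The closest known reaction type is the Moore rearrangement of 4-alkenyl- and 4-aryl-4-alkoxycyclobutenones to highly oxygenated phenols. The only selectivity required is the torquoselectivity of the ring opening, which the 4-methoxy group secures; the substituent positions follow from the connectivity of 7 (ring methoxy to C6, isopropoxy to C7, ring hydrogen to C8, enol ether methoxy to C5) and cannot be scrambled. The ester lies on the inner side of the closing terminus, which should be tolerated because the ketene terminus carries no substituent, and either geometry of the enol ether double bond would lead to 10. High dilution keeps the ketene from dimerising.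

Step 4
Reactants: 10 methyl 6-hydroxy-2,3-dimethoxy-4-isopropoxybenzoate
Product: 11 methyl 2,3-dimethoxy-6-(methoxymethoxy)-4-isopropoxybenzoate
Conditions: NaH, MOMCl, DMF, 0 °C → rt
Reagents that add atoms: chloromethyl methyl ether (MOMCl), COCCl
Why: Williamson-type O-alkylation of the only free phenol; removing the phenoxide ortho to the ester restores its electrophilicity for step 9, and the acetal is later cleaved by the acid that closes ring C.

Step 5
Reactants: 12 2,5-dimethoxybenzaldehyde
Product: 14 2,5-dimethoxyphenol, via aryl formate 13 (not isolated)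
Conditions: mCPBA, CH2Cl2, 0 °C → rt; aq. NaHCO3 wash; then K2CO3 (cat.), MeOH, rt
Reagents that add atoms: 3-chloroperbenzoic acid (mCPBA), OOC(=O)c1cccc(Cl)c1
Why: Baeyer–Villiger (Dakin-type) oxidation; the electron-rich aryl group with an ortho methoxy group migrates to oxygen in preference to hydrogen, and the formate is removed by methanolysis.

Step 6
Reactants: 14 2,5-dimethoxyphenol
Product: 15 2-(benzyloxy)-1,4-dimethoxybenzene
Conditions: BnBr, K2CO3, DMF, 50 °C
Reagents that add atoms: benzyl bromide, BrCc1ccccc1
Why: Williamson ether synthesis on a phenoxide; benzyl marks the future 4'-oxygen apart from the two methyl ethers.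

Step 7
Reactants: 15 2-(benzyloxy)-1,4-dimethoxybenzene
Product: 16 1-(benzyloxy)-4-bromo-2,5-dimethoxybenzene
Conditions: NBS, MeCN, 0 °C
Reagents that add atoms: N-bromosuccinimide, O=C1CCC(=O)N1Br
Why: Electrophilic aromatic bromination; the position para to the benzyloxy group and ortho to a methoxy group is the doubly activated, unhindered site of a 1,2,4-trialkoxybenzene, whereas the alternative site lies between two alkoxy groups.

Step 8
Reactants: 16 1-(benzyloxy)-4-bromo-2,5-dimethoxybenzene
Product: 19 1-[4-(benzyloxy)-2,5-dimethoxyphenyl]ethan-1-one, via aryllithium 17 (not isolated), via lithium hemiaminal alkoxide 18 (not isolated)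
Conditions: n-BuLi, THF, −78 °C; MeC(O)N(OMe)Me, −78 → 0 °C; 1 M HCl
Reagents that add atoms: N-methoxy-N-methylacetamide, CC(=O)N(C)OC
Why: Bromine–lithium exchange is faster than benzylic deprotonation at −78 °C; Weinreb ketone synthesis then stops at the chelated tetrahedral adduct, so no tertiary alcohol forms and the ketone is released only on work-up.

Step 9
Reactants: 11 methyl 2,3-dimethoxy-6-(methoxymethoxy)-4-isopropoxybenzoate; 19 1-[4-(benzyloxy)-2,5-dimethoxyphenyl]ethan-1-one
Product: 21 1-[4-(benzyloxy)-2,5-dimethoxyphenyl]-3-[2,3-dimethoxy-6-(methoxymethoxy)-4-isopropoxyphenyl]propane-1,3-dione, via sodium enolate 20 (not isolated)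
Conditions: 19 (1.3 equiv), NaH (3 equiv), THF, 0 °C → rt; then 11, 65 °C; AcOH quench
Reagents that add atoms: none
Why: Crossed Claisen condensation of a non-enolisable o-alkoxybenzoate with a methyl ketone enolate, the classical entry to flavone 1,3-diketones; excess base deprotonates the diketone and pulls the equilibrium over.

Step 10
Reactants: 21 1-[4-(benzyloxy)-2,5-dimethoxyphenyl]-3-[2,3-dimethoxy-6-(methoxymethoxy)-4-isopropoxyphenyl]propane-1,3-dione
Product: 23 2-[4-(benzyloxy)-2,5-dimethoxyphenyl]-5,6-dimethoxy-7-isopropoxy-4H-chromen-4-one, via hydroxy diketone 22 (not isolated)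
Conditions: conc. HCl (cat.), MeOH, 60 °C
Reagents that add atoms: none
Why: Acidic methanol cleaves the methoxymethyl acetal; the freed C8a phenol, the only hydroxyl present, adds to the ring B carbonyl and the hemiketal dehydrates to the chromen-4-one (cyclodehydration of an o-hydroxyaryl 1,3-diketone), while methyl, isopropyl and benzyl ethers are stable.

Step 11
Reactants: 23 2-[4-(benzyloxy)-2,5-dimethoxyphenyl]-5,6-dimethoxy-7-isopropoxy-4H-chromen-4-one
Product: 24 5,7-dihydroxy-2-(4-hydroxy-2,5-dimethoxyphenyl)-6-methoxy-4H-chromen-4-one (target)
Conditions: BCl3 (6 equiv), C6HMe5 (3 equiv), CH2Cl2, −78 → 0 °C; then H2O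
Reagents that add atoms: none
Why: Lewis-acid ether cleavage: BCl3 bound to the C4 carbonyl removes the peri 5-O-methyl group through a six-membered chelate, and the secondary isopropyl and the benzyl ether ionise readily, with pentamethylbenzene trapping the benzyl cation away from C8; the unchelated methyl ethers at C6, C2' and C5' need more forcing conditions.

## Compound list

1 | diisopropyl squarate (3,4-diisopropoxycyclobut-3-ene-1,2-dione) | CC(C)OC1=C(OC(C)C)C(=O)C1=O | starting material
2 | 4-hydroxy-2,3-diisopropoxycyclobut-2-en-1-one (racemic) | CC(C)OC1=C(OC(C)C)C(O)C1=O | intermediate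
3 | 3-isopropoxycyclobut-3-ene-1,2-dione | CC(C)OC1=CC(=O)C1=O | intermediate
4 | methyl (E)-3-methoxyprop-2-enoate | CO/C=C/C(=O)OC | starting material
5 | methyl (E)-3-lithio-3-methoxyprop-2-enoate | [Li]/C(OC)=C\C(=O)OC | intermediate
6 | lithium 1-[(E)-1,3-dimethoxy-3-oxoprop-1-en-1-yl]-2-isopropoxy-4-oxocyclobut-2-en-1-olate (racemic) | [Li+].[O-]C1(/C(OC)=C\C(=O)OC)C(OC(C)C)=CC1=O | intermediate
7 | methyl (E)-3-methoxy-3-(1-methoxy-2-isopropoxy-4-oxocyclobut-2-en-1-yl)prop-2-enoate (racemic) | O=C1C=C(OC(C)C)C1(OC)/C(OC)=C\C(=O)OC | intermediate
8 | methyl (2E,4Z)-3,4-dimethoxy-5-isopropoxy-7-oxohepta-2,4,6-trienoate | O=C=C\C(OC(C)C)=C(OC)/C(OC)=C\C(=O)OC | intermediate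
9 | methyl 2,3-dimethoxy-4-isopropoxy-6-oxocyclohexa-2,4-diene-1-carboxylate (racemic) | COC(=O)C1C(=O)C=C(OC(C)C)C(OC)=C1OC | intermediate
10 | methyl 6-hydroxy-2,3-dimethoxy-4-isopropoxybenzoate | COC(=O)c1c(O)cc(OC(C)C)c(OC)c1OC | intermediate
11 | methyl 2,3-dimethoxy-6-(methoxymethoxy)-4-isopropoxybenzoate | COCOc1cc(OC(C)C)c(OC)c(OC)c1C(=O)OC | intermediate
12 | 2,5-dimethoxybenzaldehyde | COc1ccc(OC)c(C=O)c1 | starting material
13 | 2,5-dimethoxyphenyl formate | COc1ccc(OC)c(OC=O)c1 | intermediate
14 | 2,5-dimethoxyphenol | COc1ccc(OC)c(O)c1 | intermediate
15 | 2-(benzyloxy)-1,4-dimethoxybenzene | COc1ccc(OC)c(OCc2ccccc2)c1 | intermediate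
16 | 1-(benzyloxy)-4-bromo-2,5-dimethoxybenzene | COc1cc(Br)c(OC)cc1OCc1ccccc1 | intermediate
17 | [4-(benzyloxy)-2,5-dimethoxyphenyl]lithium | [Li]c1cc(OC)c(OCc2ccccc2)cc1OC | intermediate
18 | lithium 1-[4-(benzyloxy)-2,5-dimethoxyphenyl]-1-[methoxy(methyl)amino]ethan-1-olate (racemic) | [Li+].CC([O-])(N(C)OC)c1cc(OC)c(OCc2ccccc2)cc1OC | intermediate
19 | 1-[4-(benzyloxy)-2,5-dimethoxyphenyl]ethan-1-one | CC(=O)c1cc(OC)c(OCc2ccccc2)cc1OC | intermediate
20 | sodium 1-[4-(benzyloxy)-2,5-dimethoxyphenyl]ethen-1-olate | [Na+].[O-]C(=C)c1cc(OC)c(OCc2ccccc2)cc1OC | intermediate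
21 | 1-[4-(benzyloxy)-2,5-dimethoxyphenyl]-3-[2,3-dimethoxy-6-(methoxymethoxy)-4-isopropoxyphenyl]propane-1,3-dione | COCOc1cc(OC(C)C)c(OC)c(OC)c1C(=O)CC(=O)c1cc(OC)c(OCc2ccccc2)cc1OC | intermediate
22 | 1-[4-(benzyloxy)-2,5-dimethoxyphenyl]-3-(6-hydroxy-2,3-dimethoxy-4-isopropoxyphenyl)propane-1,3-dione | Oc1cc(OC(C)C)c(OC)c(OC)c1C(=O)CC(=O)c1cc(OC)c(OCc2ccccc2)cc1OC | intermediate
23 | 2-[4-(benzyloxy)-2,5-dimethoxyphenyl]-5,6-dimethoxy-7-isopropoxy-4H-chromen-4-one | COc1cc(-c2cc(=O)c3c(OC)c(OC)c(OC(C)C)cc3o2)c(OC)cc1OCc1ccccc1 | intermediate
24 | 5,7-dihydroxy-2-(4-hydroxy-2,5-dimethoxyphenyl)-6-methoxy-4H-chromen-4-one | COc1cc(-c2cc(=O)c3c(O)c(OC)c(O)cc3o2)c(OC)cc1O | target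

## Step count and risk

Total: 11 steps. Longest linear sequence: 7 steps (steps 1 to 4 and 9 to 11 from diisopropyl squarate; the ring B branch, steps 5 to 8 and 9 to 11, is equally long).

**Step 3 (key step).** The most likely failure is slow six-electron closure, because the ester sits on the inner side of the closing terminus. The ketene would then be lost to dimerisation or to reaction with adventitious nucleophiles instead of cyclising. The fallback sets out from 3 and comes back at 11; it introduces the ester after ring formation. 1-Methoxyvinyllithium F1 (from methyl vinyl ether and t-BuLi) would be added to 3 and the alkoxide methylated with MeOTf to give 4-methoxy-4-(1-methoxyethenyl)-3-isopropoxycyclobut-2-en-1-one F2, which has nothing on the inner side of its alkene terminus. Heating in toluene should give 3-isopropoxy-4,5-dimethoxyphenol F3, and NaH with MOMCl would give 1-isopropoxy-2,3-dimethoxy-5-(methoxymethoxy)benzene F4. Directed ortho-lithiation (n-BuLi, TMEDA) is expected between the acetal and the methoxy group rather than next to the bulky, weakly directing isopropoxy group, and a ClCO2Me quench would give 11.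

**Step 2.** Two processes can outrun O-methylation. Alkoxide 6 can cyclise onto the cis ester (spirolactonisation), or it can be protonated by the ammonium salt formed from diisopropylamine and MeOTf. Partial deprotonation of 4 at the α-carbon is a further risk. The fallback sets out from 3 and comes back at 10; it moves the methylation to after the ring expansion. Alkoxide 6, made as in step 2, would be captured at −90 °C with Et3SiOTf, which reacts on mixing, to give methyl (E)-3-methoxy-3-[4-oxo-2-isopropoxy-1-(triethylsilyloxy)cyclobut-2-en-1-yl]prop-2-enoate F5. Thermolysis as in step 3 (a silyloxy group also rotates outward) should give methyl 6-hydroxy-2-methoxy-4-isopropoxy-3-(triethylsilyloxy)benzoate F6. Bu4NF buffered with AcOH would give methyl 3,6-dihydroxy-2-methoxy-4-isopropoxybenzoate F7. One equivalent of MeI with K2CO3 in acetone should methylate the hydroxyl that is not hydrogen-bonded to the ester and give 10.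

**Step 9.** Acyl substitution at an ester flanked by two ortho alkoxy groups may be slow, leaving the ketone enolate to self-condense. The fallback sets out from 11 and 16 and comes back at 21; it reverses the polarity. Ester 11 would be treated with Me3SiCH2Li (2.5 equiv) and then methanol to give 1-[2,3-dimethoxy-6-(methoxymethoxy)-4-isopropoxyphenyl]ethan-1-one F8. Aryllithium 17, made from 16 as in step 8, would be quenched with ClCO2Me to give methyl 4-(benzyloxy)-2,5-dimethoxybenzoate F9. The enolate of F8, formed with LiN(SiMe3)2, would then attack F9, whose ester has only one ortho substituent, to give 21.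

**Step 11.** Over-dealkylation is the main risk: the C6 methyl ether lies next to the boron-bound C5 oxygen and may be lost on prolonged exposure. Benzylation at C8 is possible if cation trapping is incomplete. The fallback sets out from 23 and comes back at 24; it separates the deprotections. Hydrogenolysis (H2, 10% Pd/C, EtOAc) would remove the benzyl group and give 2-(4-hydroxy-2,5-dimethoxyphenyl)-5,6-dimethoxy-7-isopropoxy-4H-chromen-4-one F10. AlCl3 in MeCN at room temperature, a reagent selective for chelated 5-methoxy groups and isopropyl aryl ethers, would then give 24.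

## Further compounds

F1 | step 3 | 1-methoxyvinyllithium | [Li]C(=C)OC
F2 | step 3 | 4-methoxy-4-(1-methoxyethenyl)-3-isopropoxycyclobut-2-en-1-one (racemic) | O=C1C=C(OC(C)C)C1(OC)C(OC)=C
F3 | step 3 | 3-isopropoxy-4,5-dimethoxyphenol | COc1cc(O)cc(OC(C)C)c1OC
F4 | step 3 | 1-isopropoxy-2,3-dimethoxy-5-(methoxymethoxy)benzene | COCOc1cc(OC)c(OC)c(OC(C)C)c1
F5 | step 2 | methyl (E)-3-methoxy-3-[4-oxo-2-isopropoxy-1-(triethylsilyloxy)cyclobut-2-en-1-yl]prop-2-enoate (racemic) | O=C1C=C(OC(C)C)C1(O[Si](CC)(CC)CC)/C(OC)=C\C(=O)OC
F6 | step 2 | methyl 6-hydroxy-2-methoxy-4-isopropoxy-3-(triethylsilyloxy)benzoate | COC(=O)c1c(O)cc(OC(C)C)c(O[Si](CC)(CC)CC)c1OC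
F7 | step 2 | methyl 3,6-dihydroxy-2-methoxy-4-isopropoxybenzoate | COC(=O)c1c(O)cc(OC(C)C)c(O)c1OC
F8 | step 9 | 1-[2,3-dimethoxy-6-(methoxymethoxy)-4-isopropoxyphenyl]ethan-1-one | COCOc1cc(OC(C)C)c(OC)c(OC)c1C(C)=O
F9 | step 9 | methyl 4-(benzyloxy)-2,5-dimethoxybenzoate | COC(=O)c1cc(OC)c(OCc2ccccc2)cc1OC
F10 | step 11 | 2-(4-hydroxy-2,5-dimethoxyphenyl)-5,6-dimethoxy-7-isopropoxy-4H-chromen-4-one | COc1cc(-c2cc(=O)c3c(OC)c(OC)c(OC(C)C)cc3o2)c(OC)cc1O
A1 | alternative 1 | (E)-4,6-bis(benzyloxy)-5-methoxy-2-(methoxymethoxy)benzaldehyde oxime | COCOc1cc(OCc2ccccc2)c(OC)c(OCc2ccccc2)c1/C=N/O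
A2 | alternative 1 | 1-(benzyloxy)-4-ethynyl-2,5-dimethoxybenzene | C#Cc1cc(OC)c(OCc2ccccc2)cc1OC
A3 | alternative 1 | 4,6-bis(benzyloxy)-5-methoxy-2-(methoxymethoxy)benzonitrile oxide | COCOc1cc(OCc2ccccc2)c(OC)c(OCc2ccccc2)c1C#[N+][O-]
A4 | alternative 1 | 3-[4,6-bis(benzyloxy)-5-methoxy-2-(methoxymethoxy)phenyl]-5-[4-(benzyloxy)-2,5-dimethoxyphenyl]isoxazole | COCOc1cc(OCc2ccccc2)c(OC)c(OCc2ccccc2)c1-c1cc(-c2cc(OC)c(OCc3ccccc3)cc2OC)on1
A5 | alternative 2 | methyl 4-{6-[4-(benzyloxy)-2,5-dimethoxyphenyl]-4-oxo-4H-pyran-2-yl}-2-methoxy-3-oxobutanoate (racemic) | COC(=O)C(OC)C(=O)Cc1cc(=O)cc(-c2cc(OC)c(OCc3ccccc3)cc2OC)o1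
A6 | alternative 2 | 2-[4-(benzyloxy)-2,5-dimethoxyphenyl]-5,7-dihydroxy-6-methoxy-4H-chromen-4-one | COc1cc(-c2cc(=O)c3c(O)c(OC)c(O)cc3o2)c(OC)cc1OCc1ccccc1
A7 | alternative 3 | 1-[4-(benzyloxy)-2,5-dimethoxyphenyl]-3-[2-bromo-5-methoxy-4,6-bis(methoxymethoxy)phenyl]propane-1,3-dione | COCOc1cc(Br)c(C(=O)CC(=O)c2cc(OC)c(OCc3ccccc3)cc2OC)c(OCOC)c1OC
A8 | alternative 3 | 2-[4-(benzyloxy)-2,5-dimethoxyphenyl]-6-methoxy-5,7-bis(methoxymethoxy)-4H-chromen-4-one | COCOc1cc2oc(-c3cc(OC)c(OCc4ccccc4)cc3OC)cc(=O)c2c(OCOC)c1OC
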